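Start with the easiest step there is, a subtraction on the amber table below, whose charge summer repeats.

| flask | starting material | partner | remark | time |
|---|---|---|---|---|
| amber | 0.20 M | 0.12 M | run made earlier |  |
| grey | 0.20 M | 0.18 M | run made earlier |  |
| midnight | 0.20 M | 0.120 M (fed, over 10 h) | all else is in the flask from the start; the feed brings no volume worth counting | 12 h |
| winter | 0.20 M (in portions, 2, over 10 h) | 0.120 M | first portion at the start, last at 10 h | 12 h |
| summer | 0.20 M | 0.120 M | everything together at the start | 12 h |
| dusk | 0.20 M (fed, over 10 h) | 0.120 M | all else is in the flask from the start; the feed brings no volume worth counting | 12 h |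

- amber (time / h: side product / %, target / %, starting material / %): 2.00: 12.3, 13.0, 71.0; 4.00: 17.6, 13.1, 69.7; 5.00: 18.0, 12.5, 70.1; 8.00: 18.1, 14.5, 68.9
- grey (time / min: side product / %, target / %, starting material / %): 6.00: 0, 4.6, 80.6; 12.0: 0.7, 8.6, 76.1; 30.0: 5.6, 15.6, 69.6; 80.0: 12.0, 19.4, 64.3

(readings scatter by 1 percentage point)

- the numbers in the tables scatter by 1 percentage point (one standard deviation)
- on the list of suspects stand: starting material + partner <-> intermediate A; starting material + partner <-> intermediate B; partner + intermediate A <-> intermediate C; partner + intermediate B -> target; intermediate B -> side product; 2 partner -> homo dimer

1. which flask leads in amount of side product, in percent of the starting material charged ("all alike" within 1.5 percentage points) (midnight / winter / summer / dusk / all alike)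
2. how much side product is there at the end, in percent of the starting material charged: midnight
3. how much side product is there at the end, in percent of the starting material charged: winter
4. how much side product is there at the end, in percent of the starting material charged: summer
5. how much side product is there at the end, in percent of the starting material charged: dusk

In amber the side product stands 5.8 percentage points short of its last reading at 2.00 h and 0.5 points short at 4.00 h. From these two gaps I take the tail lifetime τ, 0.816 h, the time in which a lean remainder of partner and what hangs on it shrinks by a factor e, with starting material in excess, so that the loss is pseudo-first-order. It is a rough reading, since the second gap lies below the scatter.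

Now run midnight slowly, as my own reckoning. In the first instants each drop of partner meets plenty of starting material, and binding is the quick step, for grey loses 19.4% of its starting material by 6.00 min while target stands at 4.6%.

Through the middle, partner settles where feed equals loss, at the feed rate times τ, 0.00979 M, which is far less than the 0.12 M amber begins with. Intermediate B then has two ways out: target needs a partner and side product does not, so target per side product goes with the partner level, while homo dimer needs two partners and falls with its square. I therefore rank midnight above summer, which holds its whole partner charge from the start and which I place at amber's last reading of 18.1% side product, because the partner level in midnight stands far below that charge.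

At the end the feed stops, and the 2.00 h that remain are 2.45 lifetimes, leaving 0.703% of the partner charge.

The forecast says midnight leads with 42%, then summer 18.2%, winter 14% and dusk 11%, since slow feeding “keeps partner low, which suppresses both dimer and target”.

The flasks give midnight first with 37.1%, then summer 17.6%, winter 12.4% and dusk 6.54%. Midnight dosed over 1.00 h instead gives 20.3%, and there τ is 81.6% of the dosing time, against 8.16% on the card. At 12.0 h midnight holds 0.739% of its partner charge, beside the reckoned 0.703%.

    starting material + partner ⇌ intermediate A (K = 0.879 M⁻¹, k = 0.0619 M⁻¹ s⁻¹)
    starting material + partner ⇌ intermediate B (K = 227 M⁻¹, k = 0.00271 M⁻¹ s⁻¹)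
    partner + intermediate A ⇌ intermediate C (K = 39.0 M⁻¹, k = 0.00446 M⁻¹ s⁻¹)
    partner + intermediate B → target (k = 0.0235 M⁻¹ s⁻¹)
    intermediate B → side product (k = 5.73 × 10⁻⁴ s⁻¹)
    2 partner → homo dimer (k = 0.00277 M⁻¹ s⁻¹)

Take midnight with 0.048 M of partner: the same τ sets its level at 0.00392 M, so target per side product should drop from midnight's 0.243 to 0.0971. That neighbour gives 19.4% side product and 1.85% target, a ratio of 0.0954.

(The runs were computed with made-up constants; noise was put on by code.)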